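Ring B is closed last through the C9–C10 bond (labdane numbering), the link between the oxygen-bearing spiro carbon of the tetrahydrofuran ring and the methyl-bearing quaternary carbon shared by rings A and B. The seco precursor joins a ring-A 2-acyl-1-methylcyclohexene to a spiro dihydrofuran–butyrolactone through C6(=O)–C7–C8. Iron-hydride hydrogen-atom transfer to the enol ether C9=C11 gives the tertiary α-alkoxy radical at C9, which adds 6-endo to C10, the β-carbon of the enone: one operation closes ring B and sets C9, C10 and C5. It exploits the ether oxygen on C9 (radical stabilisation) and the C6 oxygen two bonds from C10 (enone carbonyl, later the 19,6-lactone); the C8 carbinol later gives the spiro-epoxide.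

Key step: step 11

Numbering used for positions: ring A C1–C5/C10, ring B C5–C10, C18 methyl and C19 carbonyl on C4, C20 methyl on C10 (β), C17 epoxide CH2 on C8, tetrahydrofuran O–C9–C11–C12–C13, butyrolactone C13–C14–C15–O–C16.

Assumption: bromide 9 is taken as purchasable; it is otherwise one bromination step from the commercial mono-silylated but-2-yne-1,4-diol.

Step 1
Reactants: 1 methyl 2-oxocyclohexane-1-carboxylate
Product: 2 methyl (1S)-1-methyl-2-oxocyclohexane-1-carboxylate
Conditions: MeI, N-spiro binaphthyl quaternary ammonium bromide (1 mol%, enantiomer chosen for S), aq. K2CO3, toluene, −20 °C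
Reagents that add atoms: iodomethane CI
Why: Asymmetric phase-transfer C-alkylation of the β-keto ester enolate inside the chiral ammonium ion pair should set the C4 quaternary centre (S).

Step 2
Reactants: 2 methyl (1S)-1-methyl-2-oxocyclohexane-1-carboxylate
Product: 3 methyl (1S,3RS)-1,3-dimethyl-2-oxocyclohexane-1-carboxylate (both C3 epimers; C3 becomes sp2 in step 3)
Conditions: LDA, THF, −78 °C; MeI, −78 → 0 °C
Reagents that add atoms: iodomethane CI
Why: Kinetic deprotonation at the only enolisable carbon (the ring CH2 next to the ketone) and enolate C-methylation should install the future C20 methyl.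

Step 3
Reactants: 3 methyl (1S,3RS)-1,3-dimethyl-2-oxocyclohexane-1-carboxylate
Product: 4 methyl (1S)-1,3-dimethyl-2-{[(trifluoromethyl)sulfonyl]oxy}cyclohex-2-ene-1-carboxylate
Conditions: KHMDS, THF, −78 °C; PhNTf2, −78 → 0 °C
Reagents that add atoms: N-phenylbis(trifluoromethanesulfonimide) O=S(=O)(N(c1ccccc1)S(=O)(=O)C(F)(F)F)C(F)(F)F
Why: The ketone can enolise only towards the methyl-bearing carbon, so O-triflation of the potassium enolate should give the tetrasubstituted enol triflate regiospecifically.

Step 4
Reactants: 4 methyl (1S)-1,3-dimethyl-2-{[(trifluoromethyl)sulfonyl]oxy}cyclohex-2-ene-1-carboxylate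
Product: 6 methyl (1S)-2-acetyl-1,3-dimethylcyclohex-2-ene-1-carboxylate, via ethoxydiene 5 (not isolated)
Conditions: tributyl(1-ethoxyvinyl)stannane, Pd(PPh3)4 (5 mol%), CuI (10 mol%), LiCl, DMF, 80 °C; then 1 M HCl, THF, rt
Reagents that add atoms: tributyl(1-ethoxyvinyl)stannane CCCC[Sn](CCCC)(CCCC)C(=C)OCC; water O
Why: Stille coupling of the hindered vinyl triflate (copper co-catalysis, LiCl) with the acyl-anion equivalent, then hydrolysis of the enol ether, should give the methyl ketone that carries C6 and C7.

Step 5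
Reactants: 7 (R)-malic acid
Product: 8 2-[(2R,4R)-2-tert-butyl-5-oxo-1,3-dioxolan-4-yl]acetic acid (cis)
Conditions: pivalaldehyde, TsOH (cat.), H2SO4 (cat.), pentane, reflux (Dean–Stark); recrystallisation
Reagents that add atoms: pivalaldehyde CC(C)(C)C=O
Why: Acetalisation of the α-hydroxy acid gives the thermodynamic cis-dioxolanone, which stores the chirality of the future C13 in the acetal centre (self-regeneration of stereocentres).

Step 6
Reactants: 8 2-[(2R,4R)-2-tert-butyl-5-oxo-1,3-dioxolan-4-yl]acetic acid; 9 (4-bromobut-2-yn-1-yl)oxy(tert-butyl)dimethylsilane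
Product: 10 2-[(2R,4R)-2-tert-butyl-4-{4-[(tert-butyldimethylsilyl)oxy]but-2-yn-1-yl}-5-oxo-1,3-dioxolan-4-yl]acetic acid
Conditions: LiHMDS (2.2 equiv), THF, −78 °C; 9, −78 → −20 °C; aq. HCl work-up
Reagents that add atoms: none
Why: The carboxylate/enolate dianion is alkylated (SN2) by the propargylic bromide anti to the tert-butyl group, i.e. with retention at the carbinol carbon, which should create quaternary C13 in the R configuration.

Step 7
Reactants: 10 2-[(2R,4R)-2-tert-butyl-4-{4-[(tert-butyldimethylsilyl)oxy]but-2-yn-1-yl}-5-oxo-1,3-dioxolan-4-yl]acetic acid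
Product: 12 (3R)-3-hydroxy-3-(4-hydroxybut-2-yn-1-yl)oxolan-2-one, via hydroxyethyl dioxolanone 11 (not isolated)
Conditions: BH3·SMe2, THF, 0 °C; then TsOH·H2O, MeOH, rt
Reagents that add atoms: none
Why: Borane reduces the free carboxylic acid faster than the dioxolanone ester or the hindered alkyne; acid methanolysis then removes the silyl ether and lets the new primary alcohol open the dioxolanone to the γ-lactone (translactonisation) without touching C13.

Step 8
Reactants: 12 (3R)-3-hydroxy-3-(4-hydroxybut-2-yn-1-yl)oxolan-2-one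
Product: 13 (5R)-2-(hydroxymethyl)-1,7-dioxaspiro[4.4]non-2-en-6-one
Conditions: Ph3PAuCl (2 mol%), AgOTf (2 mol%), THF, 0 °C → rt; Et3N quench
Reagents that add atoms: none
Why: Gold-catalysed alkynol cycloisomerisation (5-endo-dig hydroalkoxylation) by the homopropargylic tertiary alcohol should give the 2,3-dihydrofuran, the primary propargylic alcohol being unable to cyclise.

Step 9
Reactants: 13 (5R)-2-(hydroxymethyl)-1,7-dioxaspiro[4.4]non-2-en-6-one
Product: 14 (5R)-6-oxo-1,7-dioxaspiro[4.4]non-2-ene-2-carbaldehyde
Conditions: MnO2, CH2Cl2, rt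
Reagents that add atoms: none
Why: MnO2 oxidises the allylic primary alcohol to the α-alkoxy enal under neutral conditions that spare the enol ether.

Step 10
Reactants: 6 methyl (1S)-2-acetyl-1,3-dimethylcyclohex-2-ene-1-carboxylate; 14 (5R)-6-oxo-1,7-dioxaspiro[4.4]non-2-ene-2-carbaldehyde
Product: 15 methyl (1S)-2-{(3R)-3-hydroxy-3-[(5R)-6-oxo-1,7-dioxaspiro[4.4]non-2-en-2-yl]propanoyl}-1,3-dimethylcyclohex-2-ene-1-carboxylate
Conditions: Ipc2BCl, Et3N, Et2O, 0 °C; 14, −78 → −20 °C; H2O2, pH 7 buffer, MeOH, 0 °C
Reagents that add atoms: none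
Why: Boron aldol reaction of the methyl-ketone enol borinate under reagent control (chloroborane enantiomer chosen to give the 8R carbinol, minor epimer removed by chromatography); this centre only has to be uniform, since it is oxidised in step 13.

Step 11
Reactants: 15 methyl (1S)-2-{(3R)-3-hydroxy-3-[(5R)-6-oxo-1,7-dioxaspiro[4.4]non-2-en-2-yl]propanoyl}-1,3-dimethylcyclohex-2-ene-1-carboxylate
Product: 16 methyl (4S,5R,8R,9S,10S,13R)-9,13-epoxy-8-hydroxy-6-oxo-17-norlabdan-16,15-olid-19-oate (trans-decalin, 6-ketone, 8α-OH, 9α-O spiro-tetrahydrofuran carrying the spiro-butyrolactone, 4β-CO2Me)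
Conditions: Fe(acac)3 (30 mol%), PhSiH3, EtOH/ethylene glycol, 60 °C
Reagents that add atoms: none
Why: The iron hydride formed from Fe(acac)3 and PhSiH3 transfers a hydrogen atom to C11 of the electron-rich enol ether (the tetrasubstituted, electron-poor enone is inert to it), giving the nucleophilic tertiary α-alkoxy radical at C9, which adds to C10, the β-carbon of the enone; the α-keto radical is then reduced to the iron enolate and protonated by ethanol. The closest known reaction type is the iron-mediated reductive coupling of heteroatom-substituted donor olefins with enones (hydrogen-atom-transfer-initiated Giese addition), here intramolecular. Ring B closes in the 6-endo-trig mode (carbonyl inside the tether), favoured by polarity over 5-exo attack at the α-carbon C5. C10: the C4 ester should sit pseudoaxial on the β face of the ring-A half-chair, so C9 bonds from the α face and the methyl group ends β. C9: a chair-like transition state with the C8 hydroxyl equatorial places the smaller ring oxygen axial (α) and C11 equatorial, which with the fixed 13R centre gives the required spiro diastereomer; C5: kinetic protonation of the enolate from the α face (β face covered by the C10 methyl and C4 ester) gives the trans ring fusion. The step needs cyclisation to outrun reduction of the C9 radical, which the six-membered intramolecular closure and the low stationary hydride concentration should secure.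

Step 12
Reactants: 16 methyl (4S,5R,8R,9S,10S,13R)-9,13-epoxy-8-hydroxy-6-oxo-17-norlabdan-16,15-olid-19-oate
Product: 18 (4S,5R,6R,8R,9S,10S,13R)-9,13-epoxy-8-hydroxy-17-norlabdane-19,6:16,15-diolide, via hydroxy ester 17 (not isolated)
Conditions: NaBH4, MeOH, −20 °C → rt
Reagents that add atoms: none
Why: Hydride attacks the C6 ketone from the α face (β face shielded by the axial C10 methyl and C4 ester), and the resulting axial 6β-alkoxide, 1,3-diaxial to the ester, lactonises in the same pot to the cis-fused 19,6β-lactone.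

Step 13
Reactants: 18 (4S,5R,6R,8R,9S,10S,13R)-9,13-epoxy-8-hydroxy-17-norlabdane-19,6:16,15-diolide
Product: 19 (4S,5R,6R,9S,10S,13R)-9,13-epoxy-8-oxo-17-norlabdane-19,6:16,15-diolide
Conditions: Dess–Martin periodinane, NaHCO3, CH2Cl2, rt
Reagents that add atoms: none
Why: Dess–Martin oxidation of the remaining secondary alcohol under buffered, non-basic conditions should give the 8-ketone without β-elimination of the C6 acyloxy group.

Step 14
Reactants: 19 (4S,5R,6R,9S,10S,13R)-9,13-epoxy-8-oxo-17-norlabdane-19,6:16,15-diolide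
Product: 20 (4S,5R,6R,8R,9S,10S,13R)-8,17:9,13-diepoxylabdane-19,6:16,15-diolide (CNP0105047.2)
Conditions: Me3S+ I− (1.5 equiv), KHMDS (1.3 equiv), THF, −10 °C; then 19, −10 → 0 °C
Reagents that add atoms: trimethylsulfonium iodide C[S+](C)C.[I-]
Why: Corey–Chaykovsky epoxidation: the sulfonium methylide adds irreversibly from the equatorial α face (axial β face blocked by the syn-axial C10 methyl and C6 oxygen), so betaine closure gives the epoxide with oxygen β and CH2 α as in the target, and the weakly basic ylide (base kept limiting) should not enolise the β-acyloxy ketone.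

Compound list
1 | methyl 2-oxocyclohexane-1-carboxylate | COC(=O)C1CCCCC1=O | starting material
2 | methyl (1S)-1-methyl-2-oxocyclohexane-1-carboxylate | O=C1CCCC[C@]1(C)C(=O)OC | intermediate
3 | methyl (1S,3RS)-1,3-dimethyl-2-oxocyclohexane-1-carboxylate (C3 epimers) | O=C1C(C)CCC[C@]1(C)C(=O)OC | intermediate
4 | methyl (1S)-1,3-dimethyl-2-{[(trifluoromethyl)sulfonyl]oxy}cyclohex-2-ene-1-carboxylate | CC1=C(OS(=O)(=O)C(F)(F)F)[C@](C)(CCC1)C(=O)OC | intermediate
5 | methyl (1S)-2-(1-ethoxyethenyl)-1,3-dimethylcyclohex-2-ene-1-carboxylate (ethoxydiene) | CCOC(=C)C1=C(C)CCC[C@]1(C)C(=O)OC | intermediate (not isolated)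
6 | methyl (1S)-2-acetyl-1,3-dimethylcyclohex-2-ene-1-carboxylate | CC(=O)C1=C(C)CCC[C@]1(C)C(=O)OC | intermediate
7 | (R)-malic acid | OC(=O)C[C@@H](O)C(=O)O | starting material
8 | 2-[(2R,4R)-2-tert-butyl-5-oxo-1,3-dioxolan-4-yl]acetic acid | OC(=O)C[C@H]1O[C@@H](C(C)(C)C)OC1=O | intermediate
9 | (4-bromobut-2-yn-1-yl)oxy(tert-butyl)dimethylsilane | BrCC#CCO[Si](C)(C)C(C)(C)C | starting material
10 | 2-[(2R,4R)-2-tert-butyl-4-{4-[(tert-butyldimethylsilyl)oxy]but-2-yn-1-yl}-5-oxo-1,3-dioxolan-4-yl]acetic acid | OC(=O)C[C@@]1(CC#CCO[Si](C)(C)C(C)(C)C)O[C@@H](C(C)(C)C)OC1=O | intermediate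
11 | (2R,5R)-2-tert-butyl-5-{4-[(tert-butyldimethylsilyl)oxy]but-2-yn-1-yl}-5-(2-hydroxyethyl)-1,3-dioxolan-4-one | OCC[C@@]1(CC#CCO[Si](C)(C)C(C)(C)C)O[C@@H](C(C)(C)C)OC1=O | intermediate (not isolated)
12 | (3R)-3-hydroxy-3-(4-hydroxybut-2-yn-1-yl)oxolan-2-one | OCC#CC[C@]1(CCOC1=O)O | intermediate
13 | (5R)-2-(hydroxymethyl)-1,7-dioxaspiro[4.4]non-2-en-6-one | OCC1=CC[C@]2(CCOC2=O)O1 | intermediate
14 | (5R)-6-oxo-1,7-dioxaspiro[4.4]non-2-ene-2-carbaldehyde | O=CC1=CC[C@]2(CCOC2=O)O1 | intermediate
15 | methyl (1S)-2-{(3R)-3-hydroxy-3-[(5R)-6-oxo-1,7-dioxaspiro[4.4]non-2-en-2-yl]propanoyl}-1,3-dimethylcyclohex-2-ene-1-carboxylate | CC1=C(C(=O)C[C@@H](O)C2=CC[C@]3(CCOC3=O)O2)[C@](C)(CCC1)C(=O)OC | intermediate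
16 | methyl (4S,5R,8R,9S,10S,13R)-9,13-epoxy-8-hydroxy-6-oxo-17-norlabdan-16,15-olid-19-oate | C[C@]12CCC[C@](C)(C(=O)OC)[C@@H]1C(=O)C[C@@H](O)[C@]21CC[C@]2(CCOC2=O)O1 | intermediate
17 | methyl (4S,5R,6R,8R,9S,10S,13R)-9,13-epoxy-6,8-dihydroxy-17-norlabdan-16,15-olid-19-oate (6β,8α-diol) | C[C@]12CCC[C@](C)(C(=O)OC)[C@@H]1[C@H](O)C[C@@H](O)[C@]21CC[C@]2(CCOC2=O)O1 | intermediate (not isolated)
18 | (4S,5R,6R,8R,9S,10S,13R)-9,13-epoxy-8-hydroxy-17-norlabdane-19,6:16,15-diolide | C[C@@]12CCC[C@]3(C)C(=O)O[C@H](C[C@@H](O)[C@]14CC[C@]1(CCOC1=O)O4)[C@H]23 | intermediate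
19 | (4S,5R,6R,9S,10S,13R)-9,13-epoxy-8-oxo-17-norlabdane-19,6:16,15-diolide | C[C@@]12CCC[C@]3(C)C(=O)O[C@H](CC(=O)[C@]14CC[C@]1(CCOC1=O)O4)[C@H]23 | intermediate
20 | (4S,5R,6R,8R,9S,10S,13R)-8,17:9,13-diepoxylabdane-19,6:16,15-diolide (CNP0105047.2) | C[C@@]12CCC[C@]3(C)C(=O)O[C@H](C[C@@]4(CO4)[C@]14CC[C@]1(CCOC1=O)O4)[C@H]23 | target

Total step count: 14. Longest linear sequence: 10 steps (7 → 20, steps 5–14).

Steps most likely to fail

Step 11. The C9 radical may be quenched by hydrogen-atom transfer from the iron hydride or the silane before it adds to the hindered enone, whose carbonyl is twisted out of conjugation, and the facial preference at C10 may be weak. The fallback sets out from 15: acid-catalysed Markovnikov addition of benzeneselenol across the enol ether (PPTS, CH2Cl2, 0 °C) would give the O,Se-ketal F1. Slow addition of Bu3SnH with AIBN in refluxing benzene then generates the same C9 radical by C–Se homolysis at very low hydride concentration, so that the 6-endo closure can compete. The route is rejoined at 16.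

Step 14. Enolisation of the β-acyloxy ketone towards C7 could expel the lactone carboxylate, or polar control by the α-alkoxy group could erode attack from the α face. The fallback sets out from 19: non-basic iodomethylation with the samarium carbenoid (SmI2, CH2I2, THF, rt), again from the equatorial α face, would give the 8β-hydroxy-17-iodo compound F2. Closure with K2CO3 in acetone returns the route at 20.

Step 1. Enantiofacial discrimination in the ion pair may be insufficient with the small electrophile MeI. The fallback sets out from 1: condensation with one enantiomer of valine tert-butyl ester would give the chiral enamino ester F3. Deprotonation with LDA and methylation of the chelated lithio-enamine (valine enantiomer, solvent and additive chosen together for the S sense at C4) gives the α-methyl imine F4, and mild aqueous acid hydrolysis returns the route at 2.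

Further compounds
F1 | step 11 | methyl (1S)-2-{(3R)-3-hydroxy-3-[(5R)-6-oxo-2-(phenylselanyl)-1,7-dioxaspiro[4.4]nonan-2-yl]propanoyl}-1,3-dimethylcyclohex-2-ene-1-carboxylate (either configuration at the selenoketal carbon) | CC1=C(C(=O)C[C@@H](O)C2([Se]c3ccccc3)CC[C@]3(CCOC3=O)O2)[C@](C)(CCC1)C(=O)OC
F2 | step 14 | 8β-hydroxy-17-iodo-9α,13R-epoxylabdane-19,6β:16,15-diolide | C[C@@]12CCC[C@]3(C)C(=O)O[C@H](C[C@@](O)(CI)[C@]14CC[C@]1(CCOC1=O)O4)[C@H]23
F3 | step 1 | methyl 2-[(1-tert-butoxy-3-methyl-1-oxobutan-2-yl)amino]cyclohex-1-ene-1-carboxylate (configuration of the valine unit not encoded in the SMILES of F3 and F4) | COC(=O)C1=C(NC(C(C)C)C(=O)OC(C)(C)C)CCCC1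
F4 | step 1 | methyl (1S)-2-[(1-tert-butoxy-3-methyl-1-oxobutan-2-yl)imino]-1-methylcyclohexane-1-carboxylate | COC(=O)[C@@]1(C)CCCCC1=NC(C(C)C)C(=O)OC(C)(C)C
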